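**Retrosynthetic overview**

1. Feature: C2 of dihydrofuran ring C is the benzylic carbon para to the free hydroxyl of guaiacyl ring A, and O1 is the phenol oxygen of ring B (the benzo ring of the dihydrobenzofuran). O1–C2 is therefore cut to an open (R)-2,3-diarylpropan-1-ol; two-electron oxidation of its ring A 4-alkylguaiacol gives a p-quinone methide with C2 as the electrophilic exocyclic carbon.
2. Furan ring D of the benzofuran is cut at O1'–C2' and C3'–C3a' (Sonogashira coupling with 5-endo-dig closure) into a ring B ethynyl group, made from the C5 formyl group, and 4-(3-hydroxypropyl)-2-iodo-6-methoxyphenol (benzo ring E, from eugenol).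
3. The C3 stereocenter of the open precursor comes from an auxiliary-controlled benzylation (C2–C3 bond) of a ring B arylacetyl oxazolidinone with MOM-protected vanillyl bromide (ring A, from vanillin).
4. The ring B arylacetic acid comes from methyl vanillate by O-allylation, Claisen rearrangement and ozonolysis/Pinnick oxidation. The ester is the masked C5 formyl group (LiAlH4, then MnO2), so no aldehyde meets the enolate or the hydride.
5. Order of ring formation: ring C in step 13, then ring D in step 18; rings A, B and E are bought as vanillin, methyl vanillate and eugenol.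

Key step: step 13

Remark: the SMILES encodes the trans (2S,3R) dihydrobenzofuran; the open precursor with the same spatial arrangement at C3 is the (R)-alcohol, and the route is planned for that isomer. MOM = methoxymethyl, TIPS = triisopropylsilyl.

**Route**

Step 1
Reactants: 1 methyl vanillate; 2 allyl bromide
Product: 3 methyl 4-(allyloxy)-3-methoxybenzoate
Conditions: K2CO3, acetone, reflux
Reagents that add atoms: none
Why: Williamson ether synthesis, in which the phenoxide formed by K2CO3 displaces bromide from allyl bromide while the methyl ester is untouched.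

Step 2
Reactants: 3 methyl 4-(allyloxy)-3-methoxybenzoate
Product: 5 methyl 3-allyl-4-hydroxy-5-methoxybenzoate, via ortho-dienone 4 (not isolated)
Conditions: N,N-diethylaniline, 210 °C, argon
Reagents that add atoms: none
Why: Aromatic Claisen rearrangement, whose [3,3]-sigmatropic shift can deliver the allyl group only to C5, the one free ortho position, after which dienone 4 tautomerises to the phenol.

Step 3
Reactants: 5 methyl 3-allyl-4-hydroxy-5-methoxybenzoate
Product: 6 methyl 3-allyl-5-methoxy-4-(methoxymethoxy)benzoate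
Conditions: MOMCl, i-Pr2NEt, CH2Cl2, 0 °C to rt
Reagents that add atoms: chloromethyl methyl ether, COCCl
Why: MOM ether formation by O-alkylation of the phenol gives an acetal that should survive ozone, chlorite, the sodium enolate, LiAlH4 and MnO2 and is removed by acid in step 12.

Step 4
Reactants: 6 methyl 3-allyl-5-methoxy-4-(methoxymethoxy)benzoate
Product: 9 2-[3-methoxy-5-(methoxycarbonyl)-2-(methoxymethoxy)phenyl]acetic acid, via ozonide 7 (not isolated), via arylacetaldehyde 8 (not isolated)
Conditions: O3, CH2Cl2, −78 °C; PPh3, −78 °C to rt; then NaClO2, NaH2PO4, 2-methyl-2-butene, t-BuOH/H2O, 0 °C to rt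
Reagents that add atoms: ozone, [O-][O+]=O; sodium chlorite, [Na+].[O-]Cl=O
Why: Ozonolysis with reductive work-up followed by Pinnick oxidation shortens the allyl group by one carbon to the arylacetic acid, the enolisable aldehyde 8 being oxidised without isolation under buffered conditions that leave the MOM acetal and the ester alone.

Step 5
Reactants: 9 2-[3-methoxy-5-(methoxycarbonyl)-2-(methoxymethoxy)phenyl]acetic acid; 10 (R)-4-benzyl-1,3-oxazolidin-2-one
Product: 12 methyl 3-{2-[(4R)-4-benzyl-2-oxo-1,3-oxazolidin-3-yl]-2-oxoethyl}-5-methoxy-4-(methoxymethoxy)benzoate, via mixed pivalic anhydride 11 (not isolated)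
Conditions: t-BuCOCl, Et3N, THF, −20 °C; then 10, LiCl, −20 °C to rt
Reagents that add atoms: none
Why: N-Acylation of the oxazolidinone through the mixed pivalic anhydride, with LiCl/Et3N activating the auxiliary, loads the arylacetic acid without a strong base.

Step 6
Reactants: 13 vanillin
Product: 14 3-methoxy-4-(methoxymethoxy)benzaldehyde
Conditions: MOMCl, i-Pr2NEt, CH2Cl2, 0 °C to rt
Reagents that add atoms: chloromethyl methyl ether, COCCl
Why: MOM ether formation by O-alkylation of the phenol puts on ring A the same acid-labile group as on ring B, so that one acid step frees both.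

Step 7
Reactants: 14 3-methoxy-4-(methoxymethoxy)benzaldehyde
Product: 15 [3-methoxy-4-(methoxymethoxy)phenyl]methanol
Conditions: NaBH4, MeOH, 0 °C
Reagents that add atoms: none
Why: Borohydride reduction of the aromatic aldehyde gives the benzylic alcohol and does not touch the MOM acetal.

Step 8
Reactants: 15 [3-methoxy-4-(methoxymethoxy)phenyl]methanol
Product: 16 4-(bromomethyl)-2-methoxy-1-(methoxymethoxy)benzene
Conditions: CBr4, PPh3, CH2Cl2, 0 °C; used at once
Reagents that add atoms: carbon tetrabromide, BrC(Br)(Br)Br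
Why: Appel bromination converts the benzylic alcohol into the bromide under neutral conditions that do not expose the MOM acetal to HBr.

Step 9
Reactants: 12 methyl 3-{2-[(4R)-4-benzyl-2-oxo-1,3-oxazolidin-3-yl]-2-oxoethyl}-5-methoxy-4-(methoxymethoxy)benzoate; 16 4-(bromomethyl)-2-methoxy-1-(methoxymethoxy)benzene
Product: 18 methyl 3-{(2R)-1-[(4R)-4-benzyl-2-oxo-1,3-oxazolidin-3-yl]-3-[3-methoxy-4-(methoxymethoxy)phenyl]-1-oxopropan-2-yl}-5-methoxy-4-(methoxymethoxy)benzoate, via sodium (Z)-enolate 17 (not isolated)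
Conditions: NaN(SiMe3)2, THF, −78 °C; then 16, −78 to −45 °C; AcOH quench at −78 °C
Reagents that add atoms: none
Why: Evans asymmetric alkylation, in which the chelated (Z)-sodium enolate 17 is benzylated on the face opposite the C4 benzyl group of the (R)-auxiliary, setting the (R) configuration at the new centre (the future C3).

Step 10
Reactants: 18 the alkylated imide
Product: 19 (2R)-2-[5-(hydroxymethyl)-3-methoxy-2-(methoxymethoxy)phenyl]-3-[3-methoxy-4-(methoxymethoxy)phenyl]propan-1-ol
Conditions: LiAlH4, THF, −10 to 0 °C; aqueous NaOH work-up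
Reagents that add atoms: none
Why: Hydride reduction with LiAlH4 cleaves the exocyclic imide carbonyl to the primary alcohol with release of the auxiliary and reduces the methyl ester to the benzylic alcohol, after which the stereocenter is no longer alpha to a carbonyl group.

Step 11
Reactants: 19 the diol
Product: 20 3-{(2R)-1-hydroxy-3-[3-methoxy-4-(methoxymethoxy)phenyl]propan-2-yl}-5-methoxy-4-(methoxymethoxy)benzaldehyde
Conditions: activated MnO2, CH2Cl2, rt
Reagents that add atoms: none
Why: MnO2 oxidises benzylic alcohols chemoselectively, so the ring B hydroxymethyl group should go to the aldehyde while the aliphatic primary alcohol stays.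

Step 12
Reactants: 20 the bis-MOM aldehyde
Product: 21 (R)-4-hydroxy-3-[1-hydroxy-3-(4-hydroxy-3-methoxyphenyl)propan-2-yl]-5-methoxybenzaldehyde
Conditions: 3 M aq. HCl, THF, 45 °C
Reagents that add atoms: none
Why: Acid-catalysed acetal hydrolysis removes both aryl MOM ethers, and the aldehyde, the primary alcohol and the non-enolisable stereocenter are inert to aqueous acid.

Step 13
Reactants: 21 (R)-4-hydroxy-3-[1-hydroxy-3-(4-hydroxy-3-methoxyphenyl)propan-2-yl]-5-methoxybenzaldehyde
Product: 23 (2S,3R)-2-(4-hydroxy-3-methoxyphenyl)-3-(hydroxymethyl)-7-methoxy-2,3-dihydrobenzofuran-5-carbaldehyde, via p-quinone methide 22 (not isolated)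
Conditions: graphite anode, Pt cathode, undivided cell, constant current (2 mA cm−2) to 2.0 F mol−1, n-Bu4NBF4 (0.1 M), 2,6-lutidine (2 equiv), MeCN/(CF3)2CHOH 4:1, 5 mM, rt
Reagents that add atoms: none
Why: At the carbon anode the ring A guaiacol, the more easily oxidised phenol, goes through its phenoxyl radical and a second electron loss with removal of a benzylic proton to p-quinone methide 22, whose exocyclic carbon (the future C2) is attacked by the ring B phenol oxygen to form O1–C2 and re-aromatise ring A. The closest known reaction type is the anodic (or Ag2O- or DDQ-mediated) conversion of 4-alkyl-2-methoxyphenols into p-quinone methides that oxygen nucleophiles capture at the benzylic carbon, the same closure that ends the oxidative dimerisation of 4-propenylguaiacols to dihydrobenzofuran neolignans. Ring C closes in a 5-exo-trig mode because the C=C of the quinone methide lies outside the new ring, whereas attack by the primary hydroxyl would need a four-membered closure and is not expected. The new stereocenter C2 is controlled by the existing C3 centre, the aryl group taking the face opposite the C3 hydroxymethyl group, and since phenol addition to the quinone methide is reversible the trans (2S,3R) isomer is also the thermodynamic one. The step needs oxidation of ring A and not ring B, which the C5 formyl group para to the ring B hydroxyl secures by raising that ring's oxidation potential, provided only a weak base is present so that no ring B phenolate forms; hexafluoroisopropanol stabilises the cationic intermediates without adding to the quinone methide and high dilution favours ring closure over intermolecular capture. Stopping at 2 F per mole should protect the product, whose ring A phenol is still oxidisable, from dehydrogenation to the benzofuran.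

Step 14
Reactants: 23 the dihydrobenzofuran aldehyde
Product: 24 (2S,3R)-7-methoxy-2-{3-methoxy-4-[(triisopropylsilyl)oxy]phenyl}-3-{[(triisopropylsilyl)oxy]methyl}-2,3-dihydrobenzofuran-5-carbaldehyde
Conditions: i-Pr3SiCl, imidazole, DMF, rt to 40 °C
Reagents that add atoms: chlorotriisopropylsilane, CC(C)[Si](Cl)(C(C)C)C(C)C
Why: Silyl ether formation on the phenol and the primary alcohol masks the ring A hydroxyl, whose phenoxide could otherwise reopen ring C at C2 under the basic conditions of the next two steps.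

Step 15
Reactants: 24 the bis-TIPS aldehyde
Product: 25 (2S,3R)-5-ethynyl-7-methoxy-2-{3-methoxy-4-[(triisopropylsilyl)oxy]phenyl}-3-{[(triisopropylsilyl)oxy]methyl}-2,3-dihydrobenzofuran
Conditions: dimethyl (1-diazo-2-oxopropyl)phosphonate, K2CO3, MeOH/THF, 0 °C to rt
Reagents that add atoms: dimethyl (1-diazo-2-oxopropyl)phosphonate, CC(=O)C(=[N+]=[N-])P(=O)(OC)OC
Why: Ohira–Bestmann (Seyferth–Gilbert) homologation, in which the diazomethylphosphonate anion made by methanolysis adds to the aldehyde and the derived vinylidene carbene rearranges to the terminal alkyne.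

Step 16
Reactants: 26 eugenol
Product: 27 dihydroconiferyl alcohol [4-(3-hydroxypropyl)-2-methoxyphenol]
Conditions: BH3·THF, THF, 0 °C to rt; then aq. NaOH, H2O2, 0 °C to rt
Reagents that add atoms: hydrogen peroxide, OO
Why: Hydroboration–oxidation of the terminal alkene gives the anti-Markovnikov primary alcohol, the phenol only consuming one extra hydride.

Step 17
Reactants: 27 dihydroconiferyl alcohol
Product: 28 4-(3-hydroxypropyl)-2-iodo-6-methoxyphenol
Conditions: I2, NaHCO3, THF/H2O, 0 °C to rt
Reagents that add atoms: iodine, II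
Why: Electrophilic aromatic iodination under basic conditions goes ortho to the hydroxyl (para is blocked), the phenoxide oxygen outweighing the methoxy group as director.

Step 18
Reactants: 25 the bis-TIPS alkyne; 28 4-(3-hydroxypropyl)-2-iodo-6-methoxyphenol
Product: 30 3-{2-[(2S,3R)-7-methoxy-2-{3-methoxy-4-[(triisopropylsilyl)oxy]phenyl}-3-{[(triisopropylsilyl)oxy]methyl}-2,3-dihydrobenzofuran-5-yl]-7-methoxybenzofuran-5-yl}propan-1-ol, via o-alkynylphenol 29 (not isolated)
Conditions: PdCl2(PPh3)2 (5 mol %), CuI (10 mol %), Et3N, DMF, degassed, 65 °C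
Reagents that add atoms: none
Why: Sonogashira coupling (zerovalent palladium with CuI) of the aryl iodide with the terminal alkyne gives o-alkynylphenol 29, whose phenol oxygen adds to the metal-activated triple bond in a 5-endo-dig closure to form furan ring D.

Step 19
Reactants: 30 the bis-TIPS benzofuran
Product: 31 3-{2-[(2S,3R)-2-(4-hydroxy-3-methoxyphenyl)-3-(hydroxymethyl)-7-methoxy-2,3-dihydrobenzofuran-5-yl]-7-methoxybenzofuran-5-yl}propan-1-ol (CNP0308311.1)
Conditions: n-Bu4NF, AcOH, THF, 0 °C to rt
Reagents that add atoms: none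
Why: Fluoride-mediated desilylation cleaves both triisopropylsilyl ethers, and buffering with acetic acid keeps the ring A phenol protonated so that ring C is not opened.

**Compound list**

1 | methyl vanillate (methyl 4-hydroxy-3-methoxybenzoate) | COC(=O)c1ccc(O)c(OC)c1 | starting material
2 | allyl bromide | C=CCBr | starting material
3 | methyl 4-(allyloxy)-3-methoxybenzoate | COC(=O)c1ccc(OCC=C)c(OC)c1 | intermediate
4 | methyl 5-methoxy-4-oxo-3-(prop-2-en-1-yl)cyclohexa-1,5-diene-1-carboxylate (ortho-dienone, racemic) | COC(=O)C1=CC(CC=C)C(=O)C(OC)=C1 | intermediate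
5 | methyl 3-allyl-4-hydroxy-5-methoxybenzoate | COC(=O)c1cc(CC=C)c(O)c(OC)c1 | intermediate
6 | methyl 3-allyl-5-methoxy-4-(methoxymethoxy)benzoate | COC(=O)c1cc(CC=C)c(OCOC)c(OC)c1 | intermediate
7 | methyl 3-methoxy-4-(methoxymethoxy)-5-(1,2,4-trioxolan-3-ylmethyl)benzoate (ozonide) | COC(=O)c1cc(CC2OCOO2)c(OCOC)c(OC)c1 | intermediate
8 | methyl 3-methoxy-4-(methoxymethoxy)-5-(2-oxoethyl)benzoate | COC(=O)c1cc(CC=O)c(OCOC)c(OC)c1 | intermediate
9 | 2-[3-methoxy-5-(methoxycarbonyl)-2-(methoxymethoxy)phenyl]acetic acid | COC(=O)c1cc(CC(=O)O)c(OCOC)c(OC)c1 | intermediate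
10 | (R)-4-benzyl-1,3-oxazolidin-2-one | O=C1N[C@H](Cc2ccccc2)CO1 | starting material
11 | mixed anhydride of 9 with pivalic acid | COC(=O)c1cc(CC(=O)OC(=O)C(C)(C)C)c(OCOC)c(OC)c1 | intermediate
12 | methyl 3-{2-[(4R)-4-benzyl-2-oxo-1,3-oxazolidin-3-yl]-2-oxoethyl}-5-methoxy-4-(methoxymethoxy)benzoate | COC(=O)c1cc(CC(=O)N2[C@H](Cc3ccccc3)COC2=O)c(OCOC)c(OC)c1 | intermediate
13 | vanillin | COc1cc(C=O)ccc1O | starting material
14 | 3-methoxy-4-(methoxymethoxy)benzaldehyde | COCOc1ccc(C=O)cc1OC | intermediate
15 | [3-methoxy-4-(methoxymethoxy)phenyl]methanol | COCOc1ccc(CO)cc1OC | intermediate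
16 | 4-(bromomethyl)-2-methoxy-1-(methoxymethoxy)benzene | COCOc1ccc(CBr)cc1OC | intermediate
17 | sodium (Z)-enolate of 12 | COC(=O)c1cc(/C=C(\[O-])N2[C@H](Cc3ccccc3)COC2=O)c(OCOC)c(OC)c1.[Na+] | intermediate
18 | methyl 3-{(2R)-1-[(4R)-4-benzyl-2-oxo-1,3-oxazolidin-3-yl]-3-[3-methoxy-4-(methoxymethoxy)phenyl]-1-oxopropan-2-yl}-5-methoxy-4-(methoxymethoxy)benzoate | COC(=O)c1cc(OC)c(OCOC)c(c1)[C@@H](Cc1ccc(OCOC)c(OC)c1)C(=O)N1[C@H](Cc2ccccc2)COC1=O | intermediate
19 | (2R)-2-[5-(hydroxymethyl)-3-methoxy-2-(methoxymethoxy)phenyl]-3-[3-methoxy-4-(methoxymethoxy)phenyl]propan-1-ol | OCc1cc(OC)c(OCOC)c(c1)[C@@H](Cc1ccc(OCOC)c(OC)c1)CO | intermediate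
20 | 3-{(2R)-1-hydroxy-3-[3-methoxy-4-(methoxymethoxy)phenyl]propan-2-yl}-5-methoxy-4-(methoxymethoxy)benzaldehyde | O=Cc1cc(OC)c(OCOC)c(c1)[C@@H](Cc1ccc(OCOC)c(OC)c1)CO | intermediate
21 | (R)-4-hydroxy-3-[1-hydroxy-3-(4-hydroxy-3-methoxyphenyl)propan-2-yl]-5-methoxybenzaldehyde | O=Cc1cc(OC)c(O)c(c1)[C@@H](Cc1ccc(O)c(OC)c1)CO | intermediate
22 | 4-hydroxy-3-[(2R)-1-hydroxy-3-(3-methoxy-4-oxocyclohexa-2,5-dien-1-ylidene)propan-2-yl]-5-methoxybenzaldehyde (p-quinone methide) | O=Cc1cc(OC)c(O)c(c1)[C@@H](C=C1C=CC(=O)C(OC)=C1)CO | intermediate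
23 | (2S,3R)-2-(4-hydroxy-3-methoxyphenyl)-3-(hydroxymethyl)-7-methoxy-2,3-dihydrobenzofuran-5-carbaldehyde | COc1cc([C@H]2Oc3c(OC)cc(C=O)cc3[C@@H]2CO)ccc1O | intermediate
24 | (2S,3R)-7-methoxy-2-{3-methoxy-4-[(triisopropylsilyl)oxy]phenyl}-3-{[(triisopropylsilyl)oxy]methyl}-2,3-dihydrobenzofuran-5-carbaldehyde | COc1cc([C@H]2Oc3c(OC)cc(C=O)cc3[C@@H]2CO[Si](C(C)C)(C(C)C)C(C)C)ccc1O[Si](C(C)C)(C(C)C)C(C)C | intermediate
25 | (2S,3R)-5-ethynyl-7-methoxy-2-{3-methoxy-4-[(triisopropylsilyl)oxy]phenyl}-3-{[(triisopropylsilyl)oxy]methyl}-2,3-dihydrobenzofuran | COc1cc([C@H]2Oc3c(OC)cc(C#C)cc3[C@@H]2CO[Si](C(C)C)(C(C)C)C(C)C)ccc1O[Si](C(C)C)(C(C)C)C(C)C | intermediate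
26 | eugenol | C=CCc1ccc(O)c(OC)c1 | starting material
27 | dihydroconiferyl alcohol | OCCCc1ccc(O)c(OC)c1 | intermediate
28 | 4-(3-hydroxypropyl)-2-iodo-6-methoxyphenol | OCCCc1cc(I)c(O)c(OC)c1 | intermediate
29 | 2-{[(2S,3R)-7-methoxy-2-{3-methoxy-4-[(triisopropylsilyl)oxy]phenyl}-3-{[(triisopropylsilyl)oxy]methyl}-2,3-dihydrobenzofuran-5-yl]ethynyl}-4-(3-hydroxypropyl)-6-methoxyphenol | COc1cc([C@H]2Oc3c(OC)cc(C#Cc4cc(CCCO)cc(OC)c4O)cc3[C@@H]2CO[Si](C(C)C)(C(C)C)C(C)C)ccc1O[Si](C(C)C)(C(C)C)C(C)C | intermediate
30 | 3-{2-[(2S,3R)-7-methoxy-2-{3-methoxy-4-[(triisopropylsilyl)oxy]phenyl}-3-{[(triisopropylsilyl)oxy]methyl}-2,3-dihydrobenzofuran-5-yl]-7-methoxybenzofuran-5-yl}propan-1-ol | COc1cc([C@H]2Oc3c(OC)cc(-c4cc5cc(CCCO)cc(OC)c5o4)cc3[C@@H]2CO[Si](C(C)C)(C(C)C)C(C)C)ccc1O[Si](C(C)C)(C(C)C)C(C)C | intermediate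
31 | 3-{2-[(2S,3R)-2-(4-hydroxy-3-methoxyphenyl)-3-(hydroxymethyl)-7-methoxy-2,3-dihydrobenzofuran-5-yl]-7-methoxybenzofuran-5-yl}propan-1-ol (CNP0308311.1) | COc1cc([C@H]2Oc3c(OC)cc(-c4cc5cc(CCCO)cc(OC)c5o4)cc3[C@@H]2CO)ccc1O | target

**Step count**

Total: 19 steps. Longest linear sequence: 14 steps (steps 1–5, 9–15, 18 and 19); steps 6–8 and 16–17 are side branches.

**Steps most likely to fail**

Step 13 (anodic ring closure). Three processes may defeat it: further oxidation of the product, whose ring A phenol is still free, leading to dehydrogenation of ring C to the benzofuran; coupling of phenoxyl radicals between molecules at the free ortho position of ring A; and electron loss from ring B if any of its phenolate forms. The fallback forms the same O1–C2 bond by ionisation of a benzylic alcohol instead of C–H oxidation; it sets out from acid 9 and aldehyde 14 and comes back at 23. Acid 9 would be activated as the mixed anhydride 11 and loaded onto (S)-4-benzyl-1,3-oxazolidin-2-one to give the (S)-imide F1; the enantiomeric auxiliary is needed because the boron aldol uses the enolate face opposite to that of the alkylation. Bu2BOTf and i-Pr2NEt in CH2Cl2 at −78 °C would give the dibutylboron (Z)-enolate F2, which with aldehyde 14 should give the Evans syn-aldol adduct F3 with the correct C3 configuration. LiBH4 in THF with one equivalent of MeOH at 0 °C would remove the auxiliary and leave the aryl ester, giving the diol ester F4. Aqueous HCl in THF at 45 °C would remove both MOM groups to the triol ester F5, which under the same conditions ionises at the p-hydroxybenzylic carbinol and is closed by the ring B phenol to the trans dihydrobenzofuran ester F6. LiAlH4 would reduce the ester to the benzylic alcohol F7, and MnO2 would oxidise that benzylic alcohol selectively to 23.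

Step 18 (Sonogashira coupling and ring closure). Oxidative homocoupling of alkyne 25 may outrun cross-coupling with the electron-rich iodophenol, or the sequence may stall at the open alkynylphenol. The fallback separates C–C coupling from C–O closure; it sets out from 28 and 25 and comes back at 30. Iodophenol 28 would be acetylated (Ac2O, pyridine) to the diacetate F8, which as a less electron-rich aryl iodide should couple with 25 at room temperature (PdCl2(PPh3)2, CuI, Et3N, THF) to give the diarylalkyne diacetate F9. K2CO3 in MeOH would remove both acetates to give 29, here isolated, and AuCl(PPh3) with AgOTf (2 mol % each, CH2Cl2, rt) would cycloisomerise it to 30.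

Step 9 (auxiliary-controlled benzylation). The stabilised arylacetyl enolate may react slowly enough that it breaks down or that the electron-rich benzyl bromide decomposes first, and the acidic α-aryl position may epimerise during quench and work-up. The fallback sets the stereocenter by catalytic asymmetric hydrogenation; it sets out from acid 9 and aldehyde 14 and comes back at 19. Perkin condensation (Ac2O, Et3N, 100 °C) would give the (E)-2,3-diarylacrylic acid F10. Hydrogenation with Rh(cod)2BF4 and a chiral ferrocenyl bisphosphine of the Walphos family (H2 20 bar, MeOH, Et3N; ligand enantiomer chosen so that the R acid results, to be checked against 19 from the main route) would give the (R)-2,3-diarylpropanoic acid F11. LiAlH4 would reduce both the acid and the methyl ester to diol 19.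

**Further compounds**

F1 | step 13 | methyl 3-{2-[(4S)-4-benzyl-2-oxo-1,3-oxazolidin-3-yl]-2-oxoethyl}-5-methoxy-4-(methoxymethoxy)benzoate | COC(=O)c1cc(CC(=O)N2[C@@H](Cc3ccccc3)COC2=O)c(OCOC)c(OC)c1
F2 | step 13 | dibutylboron (Z)-enolate of F1 | COC(=O)c1cc(/C=C(\OB(CCCC)CCCC)N2[C@@H](Cc3ccccc3)COC2=O)c(OCOC)c(OC)c1
F3 | step 13 | methyl 3-{(2S,3S)-1-[(4S)-4-benzyl-2-oxo-1,3-oxazolidin-3-yl]-3-hydroxy-3-[3-methoxy-4-(methoxymethoxy)phenyl]-1-oxopropan-2-yl}-5-methoxy-4-(methoxymethoxy)benzoate | COC(=O)c1cc(OC)c(OCOC)c(c1)[C@@H]([C@H](O)c1ccc(OCOC)c(OC)c1)C(=O)N1[C@@H](Cc2ccccc2)COC1=O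
F4 | step 13 | methyl 3-{(1S,2R)-1,3-dihydroxy-1-[3-methoxy-4-(methoxymethoxy)phenyl]propan-2-yl}-5-methoxy-4-(methoxymethoxy)benzoate | COC(=O)c1cc(OC)c(OCOC)c(c1)[C@@H]([C@H](O)c1ccc(OCOC)c(OC)c1)CO
F5 | step 13 | methyl 3-[(1S,2R)-1,3-dihydroxy-1-(4-hydroxy-3-methoxyphenyl)propan-2-yl]-4-hydroxy-5-methoxybenzoate | COC(=O)c1cc(OC)c(O)c(c1)[C@@H]([C@H](O)c1ccc(O)c(OC)c1)CO
F6 | step 13 | methyl (2S,3R)-2-(4-hydroxy-3-methoxyphenyl)-3-(hydroxymethyl)-7-methoxy-2,3-dihydrobenzofuran-5-carboxylate | COc1cc([C@H]2Oc3c(OC)cc(C(=O)OC)cc3[C@@H]2CO)ccc1O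
F7 | step 13 | 4-[(2S,3R)-3,5-bis(hydroxymethyl)-7-methoxy-2,3-dihydrobenzofuran-2-yl]-2-methoxyphenol | COc1cc([C@H]2Oc3c(OC)cc(CO)cc3[C@@H]2CO)ccc1O
F8 | step 18 | 3-(4-acetoxy-3-iodo-5-methoxyphenyl)propyl acetate | CC(=O)OCCCc1cc(I)c(OC(C)=O)c(OC)c1
F9 | step 18 | 3-{4-acetoxy-3-[(bis-TIPS dihydrobenzofuran-5-yl)ethynyl]-5-methoxyphenyl}propyl acetate (diacetate of 29) | COc1cc([C@H]2Oc3c(OC)cc(C#Cc4cc(CCCOC(C)=O)cc(OC)c4OC(C)=O)cc3[C@@H]2CO[Si](C(C)C)(C(C)C)C(C)C)ccc1O[Si](C(C)C)(C(C)C)C(C)C
F10 | step 9 | (E)-2-[3-methoxy-5-(methoxycarbonyl)-2-(methoxymethoxy)phenyl]-3-[3-methoxy-4-(methoxymethoxy)phenyl]acrylic acid | COC(=O)c1cc(OC)c(OCOC)c(c1)/C(C(=O)O)=C\c1ccc(OCOC)c(OC)c1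
F11 | step 9 | (2R)-2-[3-methoxy-5-(methoxycarbonyl)-2-(methoxymethoxy)phenyl]-3-[3-methoxy-4-(methoxymethoxy)phenyl]propanoic acid | COC(=O)c1cc(OC)c(OCOC)c(c1)[C@@H](Cc1ccc(OCOC)c(OC)c1)C(=O)O
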